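The data are simulated from invented constants, and the scatter is random.

Tuesday's run, charged with 0.539 of reagent per substrate at −5 °C, had turned 51 percentage points of its substrate by 10.0 h and was still moving. Friday's run, at 0.800, stalled with 80 points turned.

all flasks: substrate 0.076 M
- Friday's: reagent 0.0608 M; temperature 0 °C; the very flask that is asked about, followed so far
- Tuesday's: reagent 0.041 M; temperature −5 °C; run made earlier
- flask: reagent 0.0608 M; temperature 0 °C; time 5.0 d

| run | time / h | target / % | substrate / % |
|---|---|---|---|
| Friday's | 8.00 | 48.5 | 28.1 |
| Friday's | 12.0 | 58.1 | 24.1 |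
| Friday's | 20.0 | 68.2 | 21.2 |
| Friday's | 25.0 | 70.6 | 21.2 |
| Friday's | 40.0 | 74.3 | 19.6 |
| Friday's | 60.0 | 75.2 | 19.9 |
| Friday's | 96.0 | 75.1 | 20.3 |
| Tuesday's | 0.833 | 2.4 | 84.5 |
| Tuesday's | 1.33 | 6.0 | 79.3 |
| Tuesday's | 2.00 | 11.4 | 73.0 |
| Tuesday's | 3.00 | 16.9 | 66.4 |
| Tuesday's | 4.00 | 20.1 | 61.5 |
| Tuesday's | 6.00 | 27.7 | 55.2 |
| Tuesday's | 10.0 | 35.4 | 49.4 |

(each reading ± 0.5 percentage points)

- zeta: at 5.0 d take out 90% of the by-product then present, then wait 5.0 d
- delta: at 5.0 d add reagent, 100% of the amount charged, then wait 5.0 d
- beta: at 5.0 d raise the temperature by 25 K, then wait 5.0 d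
- alpha: change nothing and wait 5.0 d more

- additions bring no volume worth counting
- a reading or a percentage of target counts all its forms, free or not

* target, in percent of the substrate first charged, at 5.0 d
* which option adds most target ("none" when 2 percentage points or less is all one gets) (zeta / delta / beta / alpha / none)
* target present, in percent of the substrate first charged, after beta
* target present, in percent of the substrate first charged, after alpha

The bench rule says that each reagent turns one substrate, so a substrate molecule in this flask meets two forks. At the first it needs a partner. Reagent is charged below substrate, which makes it the limiting reagent, and the chance of a partner is the charge ratio. At the second fork a turned molecule ends as target or does not. Late in Friday's run, target over turned substrate reads 0.942; call this the target share.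

The product of the two chances gives 0.754 of the charge as target at 5.0 d. Alpha and zeta bring no reagent, so this reckoning expects no gain from them.

The rule stops where the ratio passes one. Delta lifts it to 1.60, so substrate becomes the limit, the first chance is capped at one, and target reckons to 94.2% of the charge, a gain of 19 points. The share was read at 0 °C, so the reckoning is silent on beta.

The forecast put target at 75.1% now, 75.2% after alpha and 76.5% after beta, and chose delta: “so delta wins clearly”.

The flask gives 74.4% at 5.0 d, 72.7% after alpha and 47.9% after beta. Delta adds most, 18 points against the 19 points reckoned from the target share of 94.2%. In this flask substrate with reagent had 99.1% of its turnover up to 5.0 d behind it by 24.0 h, and the passing of intermediate into target had 76% of its own behind it by 12.0 h. From 60.0 h to 120 h, with reagent at 0% of its charge at the end, target eased from 75.0% to 74.4% while side product rose from 1.38% to 2.08%.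

    target + by-product → side product (k = 0.00323 L mol⁻¹ min⁻¹, Ea = 53.0 kJ mol⁻¹)
    substrate + reagent → intermediate + by-product (k = 0.143 L mol⁻¹ min⁻¹, Ea = 56.0 kJ mol⁻¹)
    target → over-reaction product (k = 3.23 × 10⁻⁵ min⁻¹, Ea = 99.0 kJ mol⁻¹)
    crystals ⇌ target, rate k4*(cs4 - [target]) while solid is left; crystals form when [target] > cs4 (solubility = 0.780 mM, k = 0.0166 min⁻¹)
    intermediate ⇌ isomer of the product (K = 2.30, k = 0.00862 min⁻¹, Ea = 83.0 kJ mol⁻¹, ΔH = −19.0 kJ mol⁻¹)
    intermediate ⇌ target (K = 1.05, k = 0.0250 min⁻¹, Ea = 80.0 kJ mol⁻¹, ΔH = −57.0 kJ mol⁻¹)
    (constants at 0 °C)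

The neighbour charged with 0.036 M of reagent has a ratio of 0.474, and the target share makes that 44.6% of the charge. The computed neighbour gives 42.8% at 5.0 d.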